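Ring B (C5–C6–C7–C8–C9–C10) is first made as a cyclopentane that lacks C9. Asymmetric conjugate addition to 3-methylcyclopent-2-enone sets the quaternary carbon C5 and leaves a silyl enol ether whose C8=C10 double bond marks the bond to be widened. The key step adds chloro(methyl)carbene there and opens the chlorocyclopropane, so that C9 with its methyl group C20 is inserted between C8 and C10 and the five-membered ring becomes the six-membered 2-methyl enone C8(=O)–C9(CH3)=C10. It exploits the oxygen-bearing C8 beside the methyl-bearing C9 of ring B. Metathesis then closes ring A, a reductive hydroxymethylation sets C9 and C10, and an enone transposition opens the way to the C6–C7–C8 oxygen triad.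

Key step: step 2

Remark (atom labels): clerodane numbering of the target is used for every compound: ring A = C1–C2–C3–C4–C5–C10, ring B = C5–C6–C7–C8–C9–C10, methyl C17 on C8, C18 on C4, C19 on C5, C20 on C9, C11=C12 the vinyl link, C13–C16 the butenolide; β is the face of ring B that carries C19, α the other face.
Remark (assumption): the enantiomer of the chiral ligand in step 1 is taken to be the one that gives the (R)-configured quaternary carbon.

Step 1
Reactants: 1 3-methylcyclopent-2-en-1-one
Product: 3 trimethyl{[(3R)-3-methyl-3-(prop-1-en-2-yl)cyclopent-1-en-1-yl]oxy}silane, via aluminium enolate 2 (not isolated)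
Conditions: 2-bromopropene, t-BuLi (2 equiv), Et2O, −78 °C, then Me2AlCl; 1, Cu(OTf)2 (5 mol %), chiral phosphoramidite ligand (10 mol %), Et2O, −30 °C; TMSOTf, −30 → 0 °C
Reagents that add atoms: 2-bromopropene CC(Br)=C; trimethylsilyl trifluoromethanesulfonate C[Si](C)(C)OS(=O)(=O)C(F)(F)F
Why: Copper-catalysed asymmetric conjugate addition of an alkenylalane to the β-methyl enone should transfer the sp2 group (in preference to methyl) to C5 on the face chosen by the chiral ligand, and O-silylation of the aluminium enolate 2 then locks the enol double bond between C8 and C10.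

Step 2
Reactants: 3 trimethyl{[(3R)-3-methyl-3-(prop-1-en-2-yl)cyclopent-1-en-1-yl]oxy}silane
Product: 5 (4R)-2,4-dimethyl-4-(prop-1-en-2-yl)cyclohex-2-en-1-one, via chlorocyclopropane 4 (not isolated)
Conditions: CH3CHCl2 (3 equiv), n-BuLi (1.5 equiv), Et2O, −40 → −20 °C; then toluene, Et3N (0.2 equiv), 110 °C
Reagents that add atoms: 1,1-dichloroethane CC(Cl)Cl
Why: α-Elimination of 1,1-dichloroethane gives chloro(methyl)carbene, which adds in a [2+1] cheletropic cycloaddition to the electron-rich enol ether double bond C8=C10 of 3 to give the 6-chloro-6-methyl-1-siloxybicyclo[3.1.0]hexane 4; on heating, the C–Cl bond ionises in concert with disrotatory cleavage of the ring-fusion bond C8–C10 (cyclopropyl-to-allyl cation electrocyclic opening, pushed by the siloxy oxygen), and loss of Me3SiCl from the 2-siloxyallyl cation leaves the enone C8(=O)–C9(CH3)=C10. The closest known reaction type is the halocarbene ring expansion of silyl enol ethers to 2-substituted cycloalk-2-enones, a carbocyclic counterpart of the Ciamician–Dennstedt rearrangement and a relative of the Saegusa–Ito ring enlargement of siloxycyclopropanes. The three-membered ring is closed by the cycloaddition, and the six-membered ring B then arises by scission of the bond shared by the two small rings, not by a cyclisation. No new stereocentre survives: C5 is untouched and the cyclopropane centres are destroyed. The step needs the enol ether to out-compete the isopropenyl alkene for the carbene, which its far higher nucleophilicity should secure, and it needs chloride cis to the five-membered ring for the concerted opening, which the preference of the larger methyl group for the exo position should favour. The site of insertion is not in question, because the position of the enol double bond was fixed by the conjugate addition in step 1.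

Step 3
Reactants: 5 (4R)-2,4-dimethyl-4-(prop-1-en-2-yl)cyclohex-2-en-1-one
Product: 6 {[(4R)-3-(but-3-en-1-yl)-2,4-dimethyl-4-(prop-1-en-2-yl)cyclohex-1-en-1-yl]oxy}trimethylsilane (both C10 epimers)
Conditions: but-3-enylMgBr, CuBr·SMe2 (10 mol %), TMSCl, HMPA, THF, −78 → −40 °C
Reagents that add atoms: but-3-enylmagnesium bromide C=CCC[Mg]Br; chlorotrimethylsilane C[Si](C)(C)Cl
Why: Copper-catalysed conjugate addition of the Grignard reagent, accelerated by TMSCl, should place the butenyl arm on the β-carbon C10 and return the C8=C9 silyl enol ether regiospecifically; the configuration of the new C10 centre is of no account because step 4 makes C10 trigonal again.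

Step 4
Reactants: 6 {[(4R)-3-(but-3-en-1-yl)-2,4-dimethyl-4-(prop-1-en-2-yl)cyclohex-1-en-1-yl]oxy}trimethylsilane
Product: 7 (4S)-3-(but-3-en-1-yl)-2,4-dimethyl-4-(prop-1-en-2-yl)cyclohex-2-en-1-one
Conditions: IBX·MPO (4-methoxypyridine N-oxide complex, 1.5 equiv), DMSO, 25 °C
Reagents that add atoms: none
Why: Saegusa–Ito-type dehydrosilylation, run with the IBX·4-methoxypyridine N-oxide complex to spare the terminal alkenes, should restore the C9=C10 enone because C10 carries the only hydrogen that can be removed.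

Step 5
Reactants: 7 (4S)-3-(but-3-en-1-yl)-2,4-dimethyl-4-(prop-1-en-2-yl)cyclohex-2-en-1-one
Product: 8 (4aS)-1,4a,5-trimethyl-4,4a,7,8-tetrahydronaphthalen-2(3H)-one
Conditions: second-generation Grubbs catalyst (5 mol %), toluene (0.01 M), 80 °C
Reagents that add atoms: none
Why: Ring-closing metathesis between the terminal butenyl alkene and the 1,1-disubstituted isopropenyl alkene should close ring A with its trisubstituted C3=C4 double bond, the tetrasubstituted enone alkene being inert to the ruthenium carbene.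

Step 6
Reactants: 8 (4aS)-1,4a,5-trimethyl-4,4a,7,8-tetrahydronaphthalen-2(3H)-one
Product: 10 1-(hydroxymethyl)-1,4a,5-trimethyl-3,4,4a,7,8,8a-hexahydronaphthalen-2(1H)-one (trans-fused; 9β-CH3; 9α-CH2OH; 10α-H), via lithium enolate 9 (not isolated)
Conditions: Li (2.2 equiv), t-BuOH (1.0 equiv), NH3(l)/THF, −78 °C; NH3 evaporated; CH2O (gas), THF, −78 °C; NH4Cl
Reagents that add atoms: formaldehyde C=O
Why: Birch-type reductive alkylation of the enone: protonation of the β-carbon C10 from the axial α direction gives the trans ring fusion, and the regiodefined enolate 9 then adds to formaldehyde (aldol reaction) at C9 from the α face, away from the axial C19 methyl group, so that C20 ends β.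

Step 7
Reactants: 10 1-(hydroxymethyl)-1,4a,5-trimethyl-3,4,4a,7,8,8a-hexahydronaphthalen-2(1H)-one
Product: 11 1,4a,5-trimethyl-2-oxo-1,2,4a,7,8,8a-hexahydronaphthalene-1-carbaldehyde (9α-CHO; 9β-CH3; 10α-H)
Conditions: IBX (3.5 equiv), DMSO, 25 → 75 °C
Reagents that add atoms: none
Why: IBX oxidises the primary alcohol to the aldehyde and, at 75 °C, dehydrogenates the C8 ketone toward C7, its only enolisable side (IBX dehydrogenation), the aldehyde having no α-hydrogen.

Step 8
Reactants: 11 1,4a,5-trimethyl-2-oxo-1,2,4a,7,8,8a-hexahydronaphthalene-1-carbaldehyde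
Product: 12 1-ethenyl-1,4a,5-trimethyl-4a,7,8,8a-tetrahydronaphthalen-2(1H)-one (9α-vinyl; 9β-CH3; 10α-H)
Conditions: Ph3PCH3Br, KN(SiMe3)2, THF, −78 → 0 °C
Reagents that add atoms: methyltriphenylphosphonium bromide C[P+](c1ccccc1)(c1ccccc1)c1ccccc1.[Br-]
Why: Wittig methylenation should take place only at the aldehyde, which is far more electrophilic than the conjugated C8 ketone flanked by the quaternary C9.

Step 9
Reactants: 12 1-ethenyl-1,4a,5-trimethyl-4a,7,8,8a-tetrahydronaphthalen-2(1H)-one
Product: 13 1-ethenyl-1,2,4a,5-tetramethyl-1,2,4a,7,8,8a-hexahydronaphthalen-2-ol (8β-OH expected; either C8 epimer serves)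
Conditions: MeLi, CeCl3, THF, −78 °C; NH4Cl
Reagents that add atoms: methyllithium [Li]C
Why: 1,2-Addition of methyllithium to the enone carbonyl, with CeCl3 to suppress conjugate addition, gives the tertiary allylic alcohol, whose C8 configuration (expected from axial α attack) is erased in step 10.

Step 10
Reactants: 13 1-ethenyl-1,2,4a,5-tetramethyl-1,2,4a,7,8,8a-hexahydronaphthalen-2-ol
Product: 14 4-ethenyl-3,4,8,8a-tetramethyl-4a,5,6,8a-tetrahydronaphthalen-1(4H)-one (C6 ketone; C7=C8; 9α-vinyl; 9β-CH3; 10α-H)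
Conditions: pyridinium chlorochromate [C5H5NH][CrO3Cl] (2 equiv), 4 Å MS, CH2Cl2, 25 °C
Reagents that add atoms: none
Why: Babler–Dauben oxidative transposition: the chromate ester of the tertiary allylic alcohol undergoes a [3,3] shift to C6 and is oxidised there, which moves the oxygen to C6 and leaves the C7=C8 enone that carries C17.

Step 11
Reactants: 14 4-ethenyl-3,4,8,8a-tetramethyl-4a,5,6,8a-tetrahydronaphthalen-1(4H)-one
Product: 15 7α,8α-epoxide of 14 (2,3-epoxy-4-ethenyl-3,4,8,8a-tetramethyl-2,3,4,4a,5,6-hexahydronaphthalen-1(8aH)-one)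
Conditions: H2O2 (30 %), NaOH, MeOH, 0 → 25 °C
Reagents that add atoms: hydrogen peroxide OO
Why: Weitz–Scheffer nucleophilic epoxidation is selective for the electron-poor enone over the two isolated alkenes, and hydroperoxide should attack C8 along the axial α trajectory, the β face being shielded by the pseudoaxial C20 and C19 methyl groups, so that the C8–O bond is set α.

Step 12
Reactants: 15 7α,8α-epoxy ketone
Product: 16 4-ethenyl-3-hydroxy-3,4,8,8a-tetramethyl-3,4,4a,5,6,8a-hexahydronaphthalen-1(2H)-one (8α-OH; 8β-CH3)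
Conditions: SmI2 (2.2 equiv), THF/MeOH, −90 °C
Reagents that add atoms: none
Why: Reductive opening of the α,β-epoxy ketone by SmI2 (ketyl formation, then cleavage of the Cα–O bond at C7 and protonation) should give the aldol 16 with the C8–O bond untouched, hence 8α-OH and 8β-CH3.

Step 13
Reactants: 16 4-ethenyl-3-hydroxy-3,4,8,8a-tetramethyl-3,4,4a,5,6,8a-hexahydronaphthalen-1(2H)-one
Product: 18 4-ethenyl-2,3-dihydroxy-3,4,8,8a-tetramethyl-3,4,4a,5,6,8a-hexahydronaphthalen-1(2H)-one (7α-OH; 8α-OH), via dilithium dianion 17 (not isolated)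
Conditions: LiN(SiMe3)2 (2.3 equiv), THF, −78 °C; 2-(benzenesulfonyl)-3-phenyloxaziridine, −78 °C; NH4Cl
Reagents that add atoms: 2-(benzenesulfonyl)-3-phenyloxaziridine O=S(=O)(N1OC1c1ccccc1)c1ccccc1
Why: Davis oxidation of the enolate: the C6 ketone can enolise only toward C7, and the oxaziridine should attack C7 from the α face because the β face is flanked by the two syn-axial methyl groups C19 and C20, the low temperature and lithium counter-ion holding back retro-aldol cleavage of the C8 alkoxide.

Step 14
Reactants: 18 7α,8α-dihydroxy C6 ketone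
Product: 19 4-ethenyl-3,4,8,8a-tetramethyl-1,2,3,4,4a,5,6,8a-octahydronaphthalene-1,2,3-triol (6β-OH; 7α-OH; 8α-OH)
Conditions: Me4NBH(OAc)3 (5 equiv), AcOH/MeCN (1:1), −30 °C
Reagents that add atoms: none
Why: Evans–Saksena reduction: the acetoxyborohydride bound to the α-hydroxyl groups at C7 and C8 delivers hydride to the α face of C6, which is also the face away from the adjacent C19 methyl group, giving the equatorial 6β-alcohol trans to the 7α-hydroxyl.

Step 15
Reactants: 19 6β,7α,8α-triol
Product: 20 6β,7α-diacetate of 19 (8α-OH free)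
Conditions: Ac2O, pyridine, DMAP (10 mol %), CH2Cl2, 25 °C
Reagents that add atoms: acetic anhydride CC(=O)OC(C)=O
Why: DMAP-catalysed acetylation should esterify the two secondary alcohols and leave the tertiary C8 hydroxyl, which is flanked by the quaternary C9, free.

Step 16
Reactants: 20 6β,7α-diacetate; 21 4-bromofuran-2(5H)-one
Product: 22 target CNP0383656.1, (11E)-6β,7α-diacetoxy-8α-hydroxycleroda-3,11,13-trien-15,16-olide
Conditions: Pd(OAc)2 (10 mol %), n-Bu4NCl, NaHCO3, DMF, 60 °C
Reagents that add atoms: none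
Why: Mizoroki–Heck reaction under phosphine-free phase-transfer conditions: the butenolyl–palladium species adds to the unhindered terminal carbon C12 of the vinyl group and β-hydride elimination can only involve H-11, which should give the (E)-diene, while the mild base NaHCO3 spares the acetates and the butenolide.

Compound list
1 | 3-methylcyclopent-2-en-1-one | CC1=CC(=O)CC1 | starting material
2 | dimethyl{[(3R)-3-methyl-3-(prop-1-en-2-yl)cyclopent-1-en-1-yl]oxy}aluminium (aluminium enolate) | C=C(C)[C@]1(C)CCC(O[Al](C)C)=C1 | intermediate (not isolated)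
3 | trimethyl{[(3R)-3-methyl-3-(prop-1-en-2-yl)cyclopent-1-en-1-yl]oxy}silane | C=C(C)[C@]1(C)CCC(O[Si](C)(C)C)=C1 | intermediate
4 | {[(4R)-6-chloro-4,6-dimethyl-4-(prop-1-en-2-yl)bicyclo[3.1.0]hexan-1-yl]oxy}trimethylsilane (cyclopropane diastereomers) | C=C(C)[C@]1(C)CCC2(O[Si](C)(C)C)C1C2(C)Cl | intermediate (not isolated)
5 | (4R)-2,4-dimethyl-4-(prop-1-en-2-yl)cyclohex-2-en-1-one | C=C(C)[C@]1(C)CCC(=O)C(C)=C1 | intermediate
6 | {[(4R)-3-(but-3-en-1-yl)-2,4-dimethyl-4-(prop-1-en-2-yl)cyclohex-1-en-1-yl]oxy}trimethylsilane (both C10 epimers) | C=C(C)[C@]1(C)CCC(O[Si](C)(C)C)=C(C)C1CCC=C | intermediate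
7 | (4S)-3-(but-3-en-1-yl)-2,4-dimethyl-4-(prop-1-en-2-yl)cyclohex-2-en-1-one | C=C(C)[C@]1(C)CCC(=O)C(C)=C1CCC=C | intermediate
8 | (4aS)-1,4a,5-trimethyl-4,4a,7,8-tetrahydronaphthalen-2(3H)-one (C8 ketone, C9=C10 and C3=C4) | C1CC(=O)C(C)=C2CCC=C(C)[C@]12C | intermediate
9 | lithium 1,4a,5-trimethyl-3,4,4a,7,8,8a-hexahydronaphthalen-2-olate, trans-fused (10α-H) | C1CC(O[Li])=C(C)[C@H]2CCC=C(C)[C@]12C | intermediate (not isolated)
10 | 1-(hydroxymethyl)-1,4a,5-trimethyl-3,4,4a,7,8,8a-hexahydronaphthalen-2(1H)-one, trans-fused; 1-CH3 on the face of the 4a-CH3, CH2OH and 8a-H on the other face (9β-CH3, 9α-CH2OH, 10α-H) | C1CC(=O)[C@](C)(CO)[C@H]2CCC=C(C)[C@]12C | intermediate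
11 | 1,4a,5-trimethyl-2-oxo-1,2,4a,7,8,8a-hexahydronaphthalene-1-carbaldehyde (9α-CHO, 9β-CH3, 10α-H) | C1=CC(=O)[C@](C)(C=O)[C@H]2CCC=C(C)[C@]12C | intermediate
12 | 1-ethenyl-1,4a,5-trimethyl-4a,7,8,8a-tetrahydronaphthalen-2(1H)-one (9α-vinyl, 9β-CH3, 10α-H) | C1=CC(=O)[C@](C)(C=C)[C@H]2CCC=C(C)[C@]12C | intermediate
13 | 1-ethenyl-1,2,4a,5-tetramethyl-1,2,4a,7,8,8a-hexahydronaphthalen-2-ol (8β-OH epimer drawn; either serves) | C1=C[C@@](C)(O)[C@](C)(C=C)[C@H]2CCC=C(C)[C@]12C | intermediate
14 | 4-ethenyl-3,4,8,8a-tetramethyl-4a,5,6,8a-tetrahydronaphthalen-1(4H)-one (C6 ketone, C7=C8, 9α-vinyl, 9β-CH3, 10α-H, 5β-CH3) | O=C1C=C(C)[C@](C)(C=C)[C@H]2CCC=C(C)[C@]12C | intermediate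
15 | 7α,8α-epoxide of 14: 2,3-epoxy-4-ethenyl-3,4,8,8a-tetramethyl-2,3,4,4a,5,6-hexahydronaphthalen-1(8aH)-one | O=C1[C@@H]3O[C@]3(C)[C@](C)(C=C)[C@H]2CCC=C(C)[C@]12C | intermediate
16 | 4-ethenyl-3-hydroxy-3,4,8,8a-tetramethyl-3,4,4a,5,6,8a-hexahydronaphthalen-1(2H)-one (8α-OH, 8β-CH3) | O=C1C[C@](C)(O)[C@](C)(C=C)[C@H]2CCC=C(C)[C@]12C | intermediate
17 | dilithium salt of 16 (C6 enolate, C8 alkoxide) | [Li]OC1=C[C@](C)(O[Li])[C@](C)(C=C)[C@H]2CCC=C(C)[C@]12C | intermediate (not isolated)
18 | 4-ethenyl-2,3-dihydroxy-3,4,8,8a-tetramethyl-3,4,4a,5,6,8a-hexahydronaphthalen-1(2H)-one (7α-OH, 8α-OH) | O=C1[C@H](O)[C@](C)(O)[C@](C)(C=C)[C@H]2CCC=C(C)[C@]12C | intermediate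
19 | 4-ethenyl-3,4,8,8a-tetramethyl-1,2,3,4,4a,5,6,8a-octahydronaphthalene-1,2,3-triol (6β-OH, 7α-OH, 8α-OH) | O[C@H]1[C@H](O)[C@](C)(O)[C@](C)(C=C)[C@H]2CCC=C(C)[C@]12C | intermediate
20 | 6β,7α-diacetate of 19 (8α-OH free, 9α-vinyl) | CC(=O)O[C@H]1[C@H](OC(C)=O)[C@](C)(O)[C@](C)(C=C)[C@H]2CCC=C(C)[C@]12C | intermediate
21 | 4-bromofuran-2(5H)-one | BrC1=CC(=O)OC1 | starting material
22 | CNP0383656.1, (11E)-6β,7α-diacetoxy-8α-hydroxycleroda-3,11,13-trien-15,16-olide | CC(=O)O[C@H]1[C@H](OC(C)=O)[C@](C)(O)[C@](C)(/C=C/C2=CC(=O)OC2)[C@H]2CCC=C(C)[C@]12C | target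

Total step count: 16. Longest linear sequence: 16 steps (1 to 22; 21 is a purchased partner).

Steps most likely to fail

Step 2 (key step). The carbene may also cyclopropanate the isopropenyl group, n-BuLi may cleave the silyl enol ether before the carbenoid forms, or a cyclopropane with exo chloride may refuse the concerted opening. The fallback changes the mechanism of ring enlargement from an electrocyclic opening to a one-electron oxidative cleavage. It sets out from 3: zinc-carbenoid ethylidene transfer (Simmons–Smith reaction in the Furukawa modification; Et2Zn, CH3CHI2, CH2Cl2, 0 °C) would give {[(4R)-4,6-dimethyl-4-(prop-1-en-2-yl)bicyclo[3.1.0]hexan-1-yl]oxy}trimethylsilane F1. FeCl3 in DMF (Saegusa–Ito ring enlargement) would then break the ring-fusion bond through the alkoxy radical and give (4S)-3-chloro-2,4-dimethyl-4-(prop-1-en-2-yl)cyclohexan-1-one F2. NaOAc in MeOH would eliminate HCl and rejoin the route at 5.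

Step 13. The lithium aldolate may open ring B by retro-aldol cleavage, the enolate may add to the sulfonimine formed from the oxidant, or facial control at C7 may be poor. The fallback avoids the dianion and sets out from 16: TMSOTf/Et3N would give the bis-silyl derivative {[(C6 enol ether, 8α-silyl ether) of 16]} 4-ethenyl-3,4,8,8a-tetramethyl-1,3-bis(trimethylsilyloxy)-3,4,4a,5,6,8a-hexahydronaphthalene F3. Rubottom oxidation with dimethyldioxirane (1.0 equiv, acetone, −78 °C) should epoxidise the electron-rich enol ether from the α face and, after silyl migration, give the 7α-silyloxy ketone 4-ethenyl-3,4,8,8a-tetramethyl-2,3-bis(trimethylsilyloxy)-3,4,4a,5,6,8a-hexahydronaphthalen-1(2H)-one F4. Citric acid in MeOH would remove both silyl groups and rejoin the route at 18.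

Step 16. The bromobutenolide may decompose under the basic conditions, and insertion into the vinyl group on the quaternary C9 may be slow, so that palladium black forms first. The fallback replaces the Heck reaction by a boron-based cross-coupling and sets out from 20: cross-metathesis with vinylboronic acid pinacol ester (second-generation Hoveyda–Grubbs catalyst, CH2Cl2, 40 °C) would give the (E)-alkenylboronate, the 12-(4,4,5,5-tetramethyl-1,3,2-dioxaborolan-2-yl) derivative of 20 F5. Suzuki–Miyaura coupling of this with 21 (Pd(PPh3)4, K3PO4, THF/H2O, 50 °C) would give 22.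

Further compounds
F1 | step 2 | {[(4R)-4,6-dimethyl-4-(prop-1-en-2-yl)bicyclo[3.1.0]hexan-1-yl]oxy}trimethylsilane | C=C(C)[C@]1(C)CCC2(O[Si](C)(C)C)C1C2C
F2 | step 2 | (4S)-3-chloro-2,4-dimethyl-4-(prop-1-en-2-yl)cyclohexan-1-one (mixture at C9 and C10) | C=C(C)[C@]1(C)CCC(=O)C(C)C1Cl
F3 | step 13 | 4-ethenyl-3,4,8,8a-tetramethyl-1,3-bis(trimethylsilyloxy)-3,4,4a,5,6,8a-hexahydronaphthalene (C6 silyl enol ether, 8α-silyl ether) | C[Si](C)(C)OC1=C[C@](C)(O[Si](C)(C)C)[C@](C)(C=C)[C@H]2CCC=C(C)[C@]12C
F4 | step 13 | 4-ethenyl-3,4,8,8a-tetramethyl-2,3-bis(trimethylsilyloxy)-3,4,4a,5,6,8a-hexahydronaphthalen-1(2H)-one (7α,8α) | O=C1[C@H](O[Si](C)(C)C)[C@](C)(O[Si](C)(C)C)[C@](C)(C=C)[C@H]2CCC=C(C)[C@]12C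
F5 | step 16 | (E)-alkenylboronate: 6β,7α-diacetate 20 with C12 bearing 4,4,5,5-tetramethyl-1,3,2-dioxaborolan-2-yl | CC(=O)O[C@H]1[C@H](OC(C)=O)[C@](C)(O)[C@](C)(/C=C/B3OC(C)(C)C(C)(C)O3)[C@H]2CCC=C(C)[C@]12C
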